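The constants used here were chosen freely, and the outcome is calculated.

The starting material charged stays accounted for in a closed flask: starting material, target, isomer of the product, over-reaction product, quenched substrate and decomposition product add up to the charge. The isomer can therefore be reckoned as a share of what the quench leaves.

in all of them: starting material 0.050 M; time 6.0 h

| flask | protic impurity |
|---|---|
| noon | 0.0150 M |
| summer | 0.0220 M |
| dawn | 0.0340 M |

    starting material ⇌ target (K1 = 0.76, k1 = 0.78 h⁻¹)
    starting material ⇌ isomer of the product (K2 = 2.1, k2 = 0.31 h⁻¹)
    target ⇌ isomer of the product (k3 = 0.12 h⁻¹)
    starting material + protic impurity → quenched substrate (k4 = 160 M⁻¹ h⁻¹)
    target → over-reaction product (k5 = 0.061 h⁻¹)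
    starting material → decomposition product (k6 = 3.4 × 10⁻⁴ h⁻¹)

* which of these there is most of at the end, counted by the starting material in it, noon (starting material / target / isomer of the product / over-reaction product)
* which of these there is most of at the end, counted by the starting material in it, summer (starting material / target / isomer of the product / over-reaction product)
* which of these there is most of at the end, counted by the starting material in it, dawn (starting material / target / isomer of the product / over-reaction product)
* the largest of these amounts at the end, in percent of the starting material charged, noon
* the largest of these amounts at the end, in percent of the starting material charged, summer
* the largest of these amounts at the end, in percent of the starting material charged, dawn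

1. The bench rule says that one equivalent of protic impurity costs one equivalent of starting material, and the impurity is the limiting reagent of the quench, its charge being smaller than that of the starting material in each flask. At the start of noon the quench uses starting material 7.7 times as fast as the forward step to the isomer, so the rule is applied. By this rule, the reckoned fraction f of the charge that survives the quench is 70.0% in noon, 56.0% in summer and 32.0% in dawn.

2. The survivors interconvert. At equilibrium, starting material, target and isomer stand as 1 : 0.76 : 2.1, so the isomer's share s is 54.4% and the target's is 19.7%.

3. The rule meets its border in two ratios, both counted in turnovers.
- The relaxation half-life of starting material and isomer, by this step alone and both ways together, is 1.51 h in noon, shorter than the time. The count n is 3.96 turnovers, which leaves 6.42% of the gap open.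
- Over-reaction drains the pool through the target, here taken at its equilibrium share, and the count d is 0.0721 turnovers.

Neither count contains the impurity, so my reckoning uses one kept fraction g, 0.871, for the three flasks.

4. My reckoning gives 33.2% for noon, 26.5% for summer and 15.2% for dawn. This is the reckoned isomer yield, Y: surviving fraction times equilibrium share times kept fraction. The isomer's share is larger than those of the target and starting material, so the isomer is my choice in each flask.

5. The forecast names isomer of the product for noon, isomer of the product for summer and isomer of the product for dawn, at 33%, 24% and 17%, concluding “so the isomer leads in all three runs”. My reckoning matches its noon figure, stands higher in summer and lower in dawn.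

6. The simulation gives isomer of the product at 33.2% in noon, isomer of the product at 26.6% in summer and isomer of the product at 15.6% in dawn, each more than the other three amounts. Quenched substrate ends at 30.0% of the charge in noon, 44.0% in summer and 67.9% in dawn. Divided by Y, the isomer reads 1.00 in noon, 1.00 in summer and 1.03 in dawn.

7. The noon flask with 0.20 M of starting material holds 0.0750 equiv of protic impurity, so f is 92.5% and Y is 43.8%. The simulated isomer in that flask stands at 43.8% after 6.00 h.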